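**Plan**

1. Locants: chain C1 (acetoxy-bearing CH) to C9 (CH2 on the ring); ring C1' (stereocentre), C2'=C3', C6' (CMe2). Retrosynthesis: the formyl group goes back to a PMB-protected CH2OH, the (E)-enol acetate to a terminal alkyne, and the C3 acetoxy centre to a 2,2-disubstituted epoxy alcohol; then C4–C5 (allylic alkylation), C6=C7 (alkyne carboalumination) and last C9–C1' are cut.
2. Enabling feature: C1' is allylic to the ring C2'=C3' bond. The C9–C1' bond is therefore made by anti-SN2' displacement on the transposed allylic picolinate (oxygen on the future C3', alkene at the future C1'=C2'). One event forms the bond next to quaternary C6', sets C1' and fixes the ring alkene.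
3. Forward: enone → CBS reduction → picolinate → copper-mediated coupling with a C4 alkynyl Grignard reagent → carboalumination/hydroxymethylation (C6=C7) → bromide → methallyl alcohol dianion (C4–C5) → Sharpless epoxidation (C3) → alkyne → PMB-alkoxide opening → acetate → hydroboration and copper-catalysed acetoxylation (C1=C2) → PMB removal → oxidation.
4. Stereochemistry: C1' (S) from the CBS-derived (S)-carbinol by 1,3-anti chirality transfer; C3 (R) from the Sharpless epoxidation with D-(−)-DIPT, its C–O bond never being broken afterwards; both E alkenes from syn additions to terminal alkynes (Me–Al, H–B) followed by bond formation with retention.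

Key step: step 3

**Route**

Step 1
Reactants: 1 2,4,4-trimethylcyclohex-2-en-1-one
Product: 2 (1S)-2,4,4-trimethylcyclohex-2-en-1-ol
Conditions: (R)-2-methyl-CBS-oxazaborolidine (10 mol %), BH3·SMe2, THF, −20 °C; MeOH quench
Reagents that add atoms: none
Why: CBS (Corey–Bakshi–Shibata) reduction in which the alkenyl arm (C2) acts as the large group, so the borane bound to the (R)-catalyst should deliver hydride to the face that gives the (S)-carbinol, the centre that later relays its configuration to the ring carbon of the target.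

Step 2
Reactants: 2 (1S)-2,4,4-trimethylcyclohex-2-en-1-ol
Product: 3 (1S)-2,4,4-trimethylcyclohex-2-en-1-yl pyridine-2-carboxylate
Conditions: picolinic acid, DCC, DMAP (cat.), CH2Cl2, 0 °C → rt
Reagents that add atoms: picolinic acid OC(=O)c1ccccn1
Why: Steglich esterification that leaves the carbinol centre untouched; the picolinate is chosen because its N,O-chelation of magnesium makes it a leaving group that favours γ-attack in the next step.

Step 3
Reactants: 3 (1S)-2,4,4-trimethylcyclohex-2-en-1-yl pyridine-2-carboxylate; 4 (4-bromobut-1-yn-1-yl)trimethylsilane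
Product: 6 (S)-trimethyl[4-(2,6,6-trimethylcyclohex-2-en-1-yl)but-1-yn-1-yl]silane, via Grignard reagent 5 (not isolated)
Conditions: 4, Mg, THF, rt (gives 5, 3 equiv); CuBr·SMe2 (30 mol %), THF, −40 °C; then 3, −40 → 0 °C
Reagents that add atoms: none
Why: MgBr2 held by the pyridine nitrogen and the carbonyl oxygen of the picolinate makes the C–O bond a strong leaving group, and the alkylcopper species formed from 5 and CuBr adds oxidatively to the alkene CH carbon next to CMe2 on the face opposite to that C–O bond, giving a trivalent σ-allylcopper intermediate that collapses by reductive elimination at the same carbon (anti-SN2'). The closest known reaction type is the copper-mediated anti-SN2' substitution of secondary cyclohexenyl picolinates (and phosphates) with Grignard reagents, which runs with 1,3-chirality transfer. No ring is closed; the event moves the ring double bond into the C2'=C3' position of the target, so no separate control of alkene position is needed. The new stereocentre C1' is controlled only by the (S)-carbinol centre of 3 through the anti course, which should give (S). The step needs γ- over α-regioselectivity at a carbon flanked by the quaternary CMe2, and stereospecificity without allyl scrambling; the chelating picolinate, the low temperature and the cyclic frame, which ties the anti geometry to one ring face, are what secure them.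

Step 4
Reactants: 6 (S)-trimethyl[4-(2,6,6-trimethylcyclohex-2-en-1-yl)but-1-yn-1-yl]silane
Product: 7 (6S)-6-(but-3-yn-1-yl)-1,5,5-trimethylcyclohex-1-ene
Conditions: K2CO3 (cat.), MeOH, rt
Reagents that add atoms: none
Why: Methanolysis of the alkynyl C–Si bond by catalytic methoxide (protodesilylation) frees the terminal alkyne, while the ring alkene and the stereocentre are inert.

Step 5
Reactants: 7 (6S)-6-(but-3-yn-1-yl)-1,5,5-trimethylcyclohex-1-ene
Product: 9 (2E)-3-methyl-5-[(1S)-2,6,6-trimethylcyclohex-2-en-1-yl]pent-2-en-1-ol, via alkenylalane 8 (not isolated)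
Conditions: Me3Al (2.5 equiv), Cp2ZrCl2 (25 mol %), CH2Cl2, 0 °C → rt; then (CH2O)n, THF, 0 °C → rt
Reagents that add atoms: trimethylaluminium C[Al](C)C; formaldehyde (as paraformaldehyde) C=O
Why: Negishi zirconium-catalysed carboalumination adds Me and Al syn across the terminal alkyne with Al on the terminal carbon, and the alkenylalane is hydroxymethylated with retention, so C6=C7 should form as the E isomer while the trisubstituted ring alkene does not react.

Step 6
Reactants: 9 (2E)-3-methyl-5-[(1S)-2,6,6-trimethylcyclohex-2-en-1-yl]pent-2-en-1-ol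
Product: 10 (6S)-6-[(3E)-5-bromo-3-methylpent-3-en-1-yl]-1,5,5-trimethylcyclohex-1-ene
Conditions: PBr3 (0.4 equiv), pyridine (cat.), Et2O, −10 → 0 °C
Reagents that add atoms: phosphorus tribromide BrP(Br)Br
Why: Bromination of the primary allylic alcohol through its bromophosphite (SN2 by bromide) at low temperature, the standard way to geranyl-type bromides without allylic shift or E/Z loss.

Step 7
Reactants: 10 (6S)-6-[(3E)-5-bromo-3-methylpent-3-en-1-yl]-1,5,5-trimethylcyclohex-1-ene; 11 2-methylprop-2-en-1-ol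
Product: 13 (5E)-6-methyl-2-methylidene-8-[(1S)-2,6,6-trimethylcyclohex-2-en-1-yl]oct-5-en-1-ol, via dilithio dianion 12 (not isolated)
Conditions: 11 (3 equiv), n-BuLi (6 equiv), TMEDA, Et2O/hexane, 0 °C → rt; then 10, THF, −78 °C → rt
Reagents that add atoms: none
Why: Allylic alkylation in which the C,O-dilithiated methallyl alcohol (a symmetrical allyl anion, so both termini give the same product) attacks the primary allylic bromide by SN2, forming C4–C5 and bringing in the 2-substituted allylic alcohol needed for the epoxidation.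

Step 8
Reactants: 13 (5E)-6-methyl-2-methylidene-8-[(1S)-2,6,6-trimethylcyclohex-2-en-1-yl]oct-5-en-1-ol
Product: 14 [(2R)-2-{(3E)-4-methyl-6-[(1S)-2,6,6-trimethylcyclohex-2-en-1-yl]hex-3-en-1-yl}oxiran-2-yl]methanol
Conditions: Ti(OiPr)4 (10 mol %), D-(−)-diisopropyl tartrate (12 mol %), t-BuOOH (2 equiv, in decane), 4 Å MS, CH2Cl2, −20 °C
Reagents that add atoms: tert-butyl hydroperoxide CC(C)(C)OO
Why: Katsuki–Sharpless asymmetric epoxidation, in which the titanium tartrate complex binds the allylic hydroxyl so that only the 1,1-disubstituted allylic alkene is epoxidised, and D-(−)-DIPT should deliver oxygen to the face that gives the (R)-epoxide, which becomes C3 of the target.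

Step 9
Reactants: 14 [(2R)-2-{(3E)-4-methyl-6-[(1S)-2,6,6-trimethylcyclohex-2-en-1-yl]hex-3-en-1-yl}oxiran-2-yl]methanol
Product: 15 (2S)-2-{(3E)-4-methyl-6-[(1S)-2,6,6-trimethylcyclohex-2-en-1-yl]hex-3-en-1-yl}oxirane-2-carbaldehyde
Conditions: Dess–Martin periodinane, NaHCO3, CH2Cl2, 0 °C → rt
Reagents that add atoms: none
Why: Dess–Martin oxidation of the primary alcohol under buffered conditions; the epoxide carbon carries no hydrogen, so the stereocentre cannot epimerise (the descriptor changes only through CIP priorities).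

Step 10
Reactants: 15 (2S)-2-{(3E)-4-methyl-6-[(1S)-2,6,6-trimethylcyclohex-2-en-1-yl]hex-3-en-1-yl}oxirane-2-carbaldehyde
Product: 16 (2R)-2-ethynyl-2-{(3E)-4-methyl-6-[(1S)-2,6,6-trimethylcyclohex-2-en-1-yl]hex-3-en-1-yl}oxirane
Conditions: dimethyl (1-diazo-2-oxopropyl)phosphonate, K2CO3, MeOH, 0 °C → rt
Reagents that add atoms: dimethyl (1-diazo-2-oxopropyl)phosphonate COP(=O)(OC)C(=[N+]=[N-])C(C)=O
Why: Ohira–Bestmann (Seyferth–Gilbert) homologation, in which the diazomethylphosphonate anion adds to the aldehyde and the derived alkylidene carbene rearranges by 1,2-hydrogen shift to the terminal alkyne, without touching the quaternary centre or, at this temperature, the epoxide.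

Step 11
Reactants: 16 (2R)-2-ethynyl-2-{(3E)-4-methyl-6-[(1S)-2,6,6-trimethylcyclohex-2-en-1-yl]hex-3-en-1-yl}oxirane
Product: 17 (3R,6E)-3-{[(4-methoxybenzyl)oxy]methyl}-7-methyl-9-[(1S)-2,6,6-trimethylcyclohex-2-en-1-yl]non-6-en-1-yn-3-ol
Conditions: 4-methoxybenzyl alcohol (5 equiv), NaH (0.5 equiv), DMF, 60 °C
Reagents that add atoms: 4-methoxybenzyl alcohol COc1ccc(CO)cc1
Why: Base-catalysed SN2 opening of the 2,2-disubstituted epoxide by the alkoxide at the unsubstituted CH2, so the C3–O bond is not broken and the configuration is retained, while the future formyl carbon is protected as its PMB ether in the same step.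

Step 12
Reactants: 17 (3R,6E)-3-{[(4-methoxybenzyl)oxy]methyl}-7-methyl-9-[(1S)-2,6,6-trimethylcyclohex-2-en-1-yl]non-6-en-1-yn-3-ol
Product: 18 (3R,6E)-3-{[(4-methoxybenzyl)oxy]methyl}-7-methyl-9-[(1S)-2,6,6-trimethylcyclohex-2-en-1-yl]non-6-en-1-yn-3-yl acetate
Conditions: Ac2O, Et3N, DMAP, CH2Cl2, rt → 40 °C
Reagents that add atoms: acetic anhydride CC(=O)OC(C)=O
Why: DMAP-catalysed acetylation of the tertiary propargylic alcohol, slow but standard with excess anhydride, with no bond to C3 broken.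

Step 13
Reactants: 18 (3R,6E)-3-{[(4-methoxybenzyl)oxy]methyl}-7-methyl-9-[(1S)-2,6,6-trimethylcyclohex-2-en-1-yl]non-6-en-1-yn-3-yl acetate
Product: 20 potassium [(1E,3R,6E)-3-acetoxy-3-{[(4-methoxybenzyl)oxy]methyl}-7-methyl-9-[(1S)-2,6,6-trimethylcyclohex-2-en-1-yl]nona-1,6-dien-1-yl]trifluoroborate, via pinacol alkenylboronate 19 (not isolated)
Conditions: pinacolborane (1.5 equiv), Cp2Zr(H)Cl (10 mol %), Et3N (10 mol %), CH2Cl2, rt; then KHF2 (aq), MeOH, rt
Reagents that add atoms: pinacolborane CC1(C)OBOC1(C)C; potassium hydrogen difluoride [K+].F[H-]F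
Why: Zirconium-catalysed hydroboration of the terminal alkyne is a syn, anti-Markovnikov addition that should give the (E)-alkenylboronate with the trisubstituted alkenes untouched, and KHF2 converts it into the trifluoroborate needed for the C–O coupling.

Step 14
Reactants: 20 potassium [(1E,3R,6E)-3-acetoxy-3-{[(4-methoxybenzyl)oxy]methyl}-7-methyl-9-[(1S)-2,6,6-trimethylcyclohex-2-en-1-yl]nona-1,6-dien-1-yl]trifluoroborate
Product: 21 (1E,3R,6E)-3-{[(4-methoxybenzyl)oxy]methyl}-7-methyl-9-[(1S)-2,6,6-trimethylcyclohex-2-en-1-yl]nona-1,6-diene-1,3-diyl diacetate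
Conditions: AcOH (3 equiv), CuBr (10 mol %), DMAP (20 mol %), 4 Å MS, O2 (1 atm), CH2Cl2, 40 °C
Reagents that add atoms: acetic acid CC(=O)O
Why: Copper-catalysed oxidative (Chan–Lam type) coupling of an alkenyltrifluoroborate with a carboxylic acid, in which transmetalation, oxidation by O2 and C–O reductive elimination keep the alkene geometry, so the (E)-enol acetate should form without an aldehyde enolate that could expel the β-acetate.

Step 15
Reactants: 21 (1E,3R,6E)-3-{[(4-methoxybenzyl)oxy]methyl}-7-methyl-9-[(1S)-2,6,6-trimethylcyclohex-2-en-1-yl]nona-1,6-diene-1,3-diyl diacetate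
Product: 22 (1E,3R,6E)-3-(hydroxymethyl)-7-methyl-9-[(1S)-2,6,6-trimethylcyclohex-2-en-1-yl]nona-1,6-diene-1,3-diyl diacetate
Conditions: DDQ (1.3 equiv), CH2Cl2/pH 7 phosphate buffer (10:1), 0 °C; crude product used at once
Reagents that add atoms: none
Why: Oxidative PMB cleavage by DDQ (hydride abstraction, then hydrolysis of the oxocarbenium ion) under near-neutral conditions, which should spare the enol acetate, the tertiary acetate and the alkenes and limit acyl migration to the freed hydroxyl.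

Step 16
Reactants: 22 (1E,3R,6E)-3-(hydroxymethyl)-7-methyl-9-[(1S)-2,6,6-trimethylcyclohex-2-en-1-yl]nona-1,6-diene-1,3-diyl diacetate
Product: 23 (1E,3R,6E)-3-formyl-7-methyl-9-[(1S)-2,6,6-trimethylcyclohex-2-en-1-yl]nona-1,6-diene-1,3-diyl diacetate
Conditions: Dess–Martin periodinane, NaHCO3, CH2Cl2, 0 °C
Reagents that add atoms: none
Why: Dess–Martin oxidation of the neopentyl-type primary alcohol to an aldehyde that has no α-hydrogen and so cannot enolise or eliminate, under buffered conditions that spare the enol acetate.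

**Compound list**

1 | 2,4,4-trimethylcyclohex-2-en-1-one | CC1=CC(C)(C)CCC1=O | starting material
2 | (1S)-2,4,4-trimethylcyclohex-2-en-1-ol | O[C@H]1CCC(C)(C)C=C1C | intermediate
3 | (1S)-2,4,4-trimethylcyclohex-2-en-1-yl pyridine-2-carboxylate | O=C(O[C@H]1CCC(C)(C)C=C1C)c1ccccn1 | intermediate
4 | (4-bromobut-1-yn-1-yl)trimethylsilane | C[Si](C)(C)C#CCCBr | starting material
5 | [4-(trimethylsilyl)but-3-yn-1-yl]magnesium bromide | C[Si](C)(C)C#CCC[Mg]Br | intermediate
6 | (S)-trimethyl[4-(2,6,6-trimethylcyclohex-2-en-1-yl)but-1-yn-1-yl]silane | C[Si](C)(C)C#CCC[C@@H]1C(C)=CCCC1(C)C | intermediate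
7 | (6S)-6-(but-3-yn-1-yl)-1,5,5-trimethylcyclohex-1-ene | C#CCC[C@@H]1C(C)=CCCC1(C)C | intermediate
8 | dimethyl{(1E)-2-methyl-4-[(1S)-2,6,6-trimethylcyclohex-2-en-1-yl]but-1-en-1-yl}alane | C[Al](C)/C=C(\C)CC[C@@H]1C(C)=CCCC1(C)C | intermediate
9 | (2E)-3-methyl-5-[(1S)-2,6,6-trimethylcyclohex-2-en-1-yl]pent-2-en-1-ol | OC/C=C(\C)CC[C@@H]1C(C)=CCCC1(C)C | intermediate
10 | (6S)-6-[(3E)-5-bromo-3-methylpent-3-en-1-yl]-1,5,5-trimethylcyclohex-1-ene | BrC/C=C(\C)CC[C@@H]1C(C)=CCCC1(C)C | intermediate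
11 | 2-methylprop-2-en-1-ol | CC(=C)CO | starting material
12 | dilithio derivative of 2-methylprop-2-en-1-ol (C,O-dianion) | [Li]CC(=C)CO[Li] | intermediate
13 | (5E)-6-methyl-2-methylidene-8-[(1S)-2,6,6-trimethylcyclohex-2-en-1-yl]oct-5-en-1-ol | OCC(=C)CC/C=C(\C)CC[C@@H]1C(C)=CCCC1(C)C | intermediate
14 | [(2R)-2-{(3E)-4-methyl-6-[(1S)-2,6,6-trimethylcyclohex-2-en-1-yl]hex-3-en-1-yl}oxiran-2-yl]methanol | OC[C@]1(CC/C=C(\C)CC[C@@H]2C(C)=CCCC2(C)C)CO1 | intermediate
15 | (2S)-2-{(3E)-4-methyl-6-[(1S)-2,6,6-trimethylcyclohex-2-en-1-yl]hex-3-en-1-yl}oxirane-2-carbaldehyde | O=C[C@]1(CC/C=C(\C)CC[C@@H]2C(C)=CCCC2(C)C)CO1 | intermediate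
16 | (2R)-2-ethynyl-2-{(3E)-4-methyl-6-[(1S)-2,6,6-trimethylcyclohex-2-en-1-yl]hex-3-en-1-yl}oxirane | C#C[C@]1(CC/C=C(\C)CC[C@@H]2C(C)=CCCC2(C)C)CO1 | intermediate
17 | (3R,6E)-3-{[(4-methoxybenzyl)oxy]methyl}-7-methyl-9-[(1S)-2,6,6-trimethylcyclohex-2-en-1-yl]non-6-en-1-yn-3-ol | C#C[C@](O)(CC/C=C(\C)CC[C@@H]1C(C)=CCCC1(C)C)COCc1ccc(OC)cc1 | intermediate
18 | (3R,6E)-3-{[(4-methoxybenzyl)oxy]methyl}-7-methyl-9-[(1S)-2,6,6-trimethylcyclohex-2-en-1-yl]non-6-en-1-yn-3-yl acetate | C#C[C@](OC(C)=O)(CC/C=C(\C)CC[C@@H]1C(C)=CCCC1(C)C)COCc1ccc(OC)cc1 | intermediate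
19 | (1E,3R,6E)-3-{[(4-methoxybenzyl)oxy]methyl}-7-methyl-1-(4,4,5,5-tetramethyl-1,3,2-dioxaborolan-2-yl)-9-[(1S)-2,6,6-trimethylcyclohex-2-en-1-yl]nona-1,6-dien-3-yl acetate | CC1(C)OB(/C=C/[C@](OC(C)=O)(CC/C=C(\C)CC[C@@H]2C(C)=CCCC2(C)C)COCc3ccc(OC)cc3)OC1(C)C | intermediate
20 | potassium [(1E,3R,6E)-3-acetoxy-3-{[(4-methoxybenzyl)oxy]methyl}-7-methyl-9-[(1S)-2,6,6-trimethylcyclohex-2-en-1-yl]nona-1,6-dien-1-yl]trifluoroborate | [K+].F[B-](F)(F)/C=C/[C@](OC(C)=O)(CC/C=C(\C)CC[C@@H]1C(C)=CCCC1(C)C)COCc1ccc(OC)cc1 | intermediate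
21 | (1E,3R,6E)-3-{[(4-methoxybenzyl)oxy]methyl}-7-methyl-9-[(1S)-2,6,6-trimethylcyclohex-2-en-1-yl]nona-1,6-diene-1,3-diyl diacetate | CC(=O)O/C=C/[C@](OC(C)=O)(CC/C=C(\C)CC[C@@H]1C(C)=CCCC1(C)C)COCc1ccc(OC)cc1 | intermediate
22 | (1E,3R,6E)-3-(hydroxymethyl)-7-methyl-9-[(1S)-2,6,6-trimethylcyclohex-2-en-1-yl]nona-1,6-diene-1,3-diyl diacetate | CC(=O)O/C=C/[C@](OC(C)=O)(CC/C=C(\C)CC[C@@H]1C(C)=CCCC1(C)C)CO | intermediate
23 | (1E,3R,6E)-3-formyl-7-methyl-9-[(1S)-2,6,6-trimethylcyclohex-2-en-1-yl]nona-1,6-diene-1,3-diyl diacetate | CC(=O)O/C=C/[C@@](C=O)(CC/C=C(\C)CC[C@@H]1C(C)=CCCC1(C)C)OC(C)=O | target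

**Step count**

Total: 16 steps. Longest linear sequence: 16 steps (1 → 23).

**Three steps most likely to fail**

Step 3. The copper reagent may attack the carbinol carbon directly (α-substitution) or react sluggishly at the alkene carbon that adjoins CMe2, and the allylcopper intermediate may equilibrate with loss of stereospecificity. The fallback sets out from 1 and comes back to the route at 6. Reduction of 1 with the enantiomeric (S)-2-methyl-CBS-oxazaborolidine and BH3·SMe2 should give (1R)-2,4,4-trimethylcyclohex-2-en-1-ol F1. Johnson–Claisen rearrangement (MeC(OEt)3, cat. EtCO2H, 140 °C) delivers the carbon suprafacially, on the face of the C–O bond, so the (R)-alcohol should give ethyl 2-[(1S)-2,6,6-trimethylcyclohex-2-en-1-yl]acetate F2. LiAlH4 reduction should give 2-[(1S)-2,6,6-trimethylcyclohex-2-en-1-yl]ethan-1-ol F3, and I2/PPh3/imidazole should give (6S)-6-(2-iodoethyl)-1,5,5-trimethylcyclohex-1-ene F4. Alkylation of LiC≡CSiMe3 with F4 in THF/DMPU should give 6.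

Step 11. The opening of the hindered epoxide under basic conditions may be slow, with competing loss of acetylene from the tertiary propargylic alkoxide (retro-alkynylation). The fallback sets out from 14 and comes back at 17, opening the epoxide before the alkyne exists. Treatment of 14 with 4-methoxybenzyl alcohol and NaH (THF/DMF, 50 °C; attack at either CH2 after Payne equilibration leads to the same enantiomer) should give (2R,5E)-2-{[(4-methoxybenzyl)oxy]methyl}-6-methyl-8-[(1S)-2,6,6-trimethylcyclohex-2-en-1-yl]oct-5-ene-1,2-diol F5. TEMPO/PhI(OAc)2 should oxidise only the primary alcohol to (2S,5E)-2-hydroxy-2-{[(4-methoxybenzyl)oxy]methyl}-6-methyl-8-[(1S)-2,6,6-trimethylcyclohex-2-en-1-yl]oct-5-enal F6. Ohira–Bestmann homologation of F6 should give 17.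

Step 15. Once the PMB group is removed, the tertiary acetate can shift to the free primary hydroxyl through the cyclic orthoester (1,2-acyl migration), and the migrated material can no longer be oxidised to the target. The fallback sets out from 17 and comes back at 23, putting the tertiary acetate on last. Hydroboration of 17 as in step 13 should give the pinacol alkenylboronate of the free tertiary alcohol F7, and KHF2 should give the corresponding potassium alkenyltrifluoroborate F8. Copper-catalysed coupling with AcOH as in step 14 should give (1E,3R,6E)-3-hydroxy-3-{[(4-methoxybenzyl)oxy]methyl}-7-methyl-9-[(1S)-2,6,6-trimethylcyclohex-2-en-1-yl]nona-1,6-dien-1-yl acetate F9. DDQ should give (1E,3R,6E)-3-hydroxy-3-(hydroxymethyl)-7-methyl-9-[(1S)-2,6,6-trimethylcyclohex-2-en-1-yl]nona-1,6-dien-1-yl acetate F10, in which no ester can reach the primary hydroxyl. TEMPO/PhI(OAc)2 should give (1E,3R,6E)-3-formyl-3-hydroxy-7-methyl-9-[(1S)-2,6,6-trimethylcyclohex-2-en-1-yl]nona-1,6-dien-1-yl acetate F11, and Ac2O/DMAP/Et3N should acetylate its tertiary hydroxyl to give 23.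

**Further compounds**

F1 | step 3 | (1R)-2,4,4-trimethylcyclohex-2-en-1-ol | O[C@@H]1CCC(C)(C)C=C1C
F2 | step 3 | ethyl 2-[(1S)-2,6,6-trimethylcyclohex-2-en-1-yl]acetate | CCOC(=O)C[C@@H]1C(C)=CCCC1(C)C
F3 | step 3 | 2-[(1S)-2,6,6-trimethylcyclohex-2-en-1-yl]ethan-1-ol | OCC[C@@H]1C(C)=CCCC1(C)C
F4 | step 3 | (6S)-6-(2-iodoethyl)-1,5,5-trimethylcyclohex-1-ene | ICC[C@@H]1C(C)=CCCC1(C)C
F5 | step 11 | (2R,5E)-2-{[(4-methoxybenzyl)oxy]methyl}-6-methyl-8-[(1S)-2,6,6-trimethylcyclohex-2-en-1-yl]oct-5-ene-1,2-diol | OC[C@](O)(CC/C=C(\C)CC[C@@H]1C(C)=CCCC1(C)C)COCc1ccc(OC)cc1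
F6 | step 11 | (2S,5E)-2-hydroxy-2-{[(4-methoxybenzyl)oxy]methyl}-6-methyl-8-[(1S)-2,6,6-trimethylcyclohex-2-en-1-yl]oct-5-enal | O=C[C@](O)(CC/C=C(\C)CC[C@@H]1C(C)=CCCC1(C)C)COCc1ccc(OC)cc1
F7 | step 15 | (1E,3R,6E)-3-{[(4-methoxybenzyl)oxy]methyl}-7-methyl-1-(4,4,5,5-tetramethyl-1,3,2-dioxaborolan-2-yl)-9-[(1S)-2,6,6-trimethylcyclohex-2-en-1-yl]nona-1,6-dien-3-ol | CC1(C)OB(/C=C/[C@](O)(CC/C=C(\C)CC[C@@H]2C(C)=CCCC2(C)C)COCc3ccc(OC)cc3)OC1(C)C
F8 | step 15 | potassium [(1E,3R,6E)-3-hydroxy-3-{[(4-methoxybenzyl)oxy]methyl}-7-methyl-9-[(1S)-2,6,6-trimethylcyclohex-2-en-1-yl]nona-1,6-dien-1-yl]trifluoroborate | [K+].F[B-](F)(F)/C=C/[C@](O)(CC/C=C(\C)CC[C@@H]1C(C)=CCCC1(C)C)COCc1ccc(OC)cc1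
F9 | step 15 | (1E,3R,6E)-3-hydroxy-3-{[(4-methoxybenzyl)oxy]methyl}-7-methyl-9-[(1S)-2,6,6-trimethylcyclohex-2-en-1-yl]nona-1,6-dien-1-yl acetate | CC(=O)O/C=C/[C@](O)(CC/C=C(\C)CC[C@@H]1C(C)=CCCC1(C)C)COCc1ccc(OC)cc1
F10 | step 15 | (1E,3R,6E)-3-hydroxy-3-(hydroxymethyl)-7-methyl-9-[(1S)-2,6,6-trimethylcyclohex-2-en-1-yl]nona-1,6-dien-1-yl acetate | CC(=O)O/C=C/[C@](O)(CC/C=C(\C)CC[C@@H]1C(C)=CCCC1(C)C)CO
F11 | step 15 | (1E,3R,6E)-3-formyl-3-hydroxy-7-methyl-9-[(1S)-2,6,6-trimethylcyclohex-2-en-1-yl]nona-1,6-dien-1-yl acetate | CC(=O)O/C=C/[C@](O)(CC/C=C(\C)CC[C@@H]1C(C)=CCCC1(C)C)C=O
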